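**Retrosynthetic overview**
1. The target comes from a 7-hydroxy-azaphilone (6,8-dione) by C5 chlorination and a final 7-OH-directed reduction of the C8 ketone (sets C8, trans-diol).
2. The pyran ring is the only ring built. It closes in the same operation that dearomatizes the purchased benzene ring and sets C7: catalytic asymmetric hydroxylative dearomatization of an o-alkynyl resorcinaldehyde, then 6-endo cycloisomerization.
3. The aryl–alkyne bond is made by Sonogashira coupling of a bromoresorcinaldehyde (two steps from 5-bromoresorcinol) with the side-chain enyne diol.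
4. The enyne diol comes from chelation-controlled MeMgBr addition to an α-hydroxy enynone (sets C3'), itself made from a C4 diyne and an α-benzoyloxy aldehyde.
5. The first stereocentres (C5', then C4') are set by a one-pot organocatalytic transfer hydrogenation/α-benzoyloxylation of achiral 3-methylpent-2-enal.

Assumption: 1 is bought as the commercial E/Z mixture and used as such, because the iminium geometries interconvert and converge on one enantiomer (the E isomer is drawn).

**Step 1**
Reactants: 1 3-methylpent-2-enal
Product: 3 (2S,3S)-3-methyl-1-oxopentan-2-yl benzoate, via (S)-3-methylpentanal 2 (not isolated)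
Conditions: (S)-2-tert-butyl-3-methylimidazolidin-4-one·CCl3CO2H (20 mol %), Hantzsch ester (1.05 equiv), CHCl3, −30 °C; then (S)-2-(triphenylmethyl)pyrrolidine (10 mol %), (PhCO2)2 (1.2 equiv), hydroquinone (10 mol %), THF, 0 °C
Reagents that add atoms: dibenzoyl peroxide O=C(OOC(=O)c1ccccc1)c1ccccc1
Why: Iminium-catalysed transfer hydrogenation delivers hydride to the face of the β-carbon away from the tert-butyl group and sets the first stereocentre (3S) from an achiral enal (about 90% ee expected for methyl against ethyl); enamine-catalysed α-benzoyloxylation on the face away from the trityl group then sets 2S under catalyst control, so the minor 3R aldehyde ends up as a separable diastereomer.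

**Step 2**
Reactants: 3 (2S,3S)-3-methyl-1-oxopentan-2-yl benzoate; 4 1,4-bis(trimethylsilyl)buta-1,3-diyne
Product: 7 (3E,6S,7S)-7-methyl-1-(trimethylsilyl)non-3-en-1-yne-5,6-diol (both C5 epimers), via lithium 4-(trimethylsilyl)buta-1,3-diynide 5 (not isolated), via lithium alkoxide of diynol benzoate 6 (not isolated)
Conditions: 4 (1.15 equiv), MeLi·LiBr (1.1 equiv), THF, 0 °C to rt; add 3, −78 °C; then NaAlH2(OCH2CH2OCH3)2 (4 equiv), −78 °C to rt; aq. potassium sodium tartrate
Reagents that add atoms: none
Why: Acetylide 1,2-addition to the aldehyde, then alkoxide-directed trans-hydroalumination of the proximal alkyne only (propargylic alcohol to E-allylic alcohol reduction), which also cleaves the benzoate; the new carbinol centre need not be controlled because step 3 oxidises it.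

**Step 3**
Reactants: 7 (3E,6S,7S)-7-methyl-1-(trimethylsilyl)non-3-en-1-yne-5,6-diol
Product: 8 (3E,6S,7S)-6-hydroxy-7-methyl-1-(trimethylsilyl)non-3-en-1-yn-5-one
Conditions: MnO2 (activated, 20 equiv), CH2Cl2, rt
Reagents that add atoms: none
Why: Chemoselective MnO2 oxidation of the allylic hydroxyl merges both C5 epimers into one ketone and leaves the saturated C6 carbinol and C7 untouched.

**Step 4**
Reactants: 8 (3E,6S,7S)-6-hydroxy-7-methyl-1-(trimethylsilyl)non-3-en-1-yn-5-one
Product: 9 (3E,5R,6S,7S)-5,7-dimethyl-1-(trimethylsilyl)non-3-en-1-yne-5,6-diol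
Conditions: MeMgBr (3.5 equiv), THF, −78 to −40 °C; aq. NH4Cl
Reagents that add atoms: methylmagnesium bromide C[Mg]Br
Why: Cram chelation-controlled Grignard addition: the magnesium alkoxide of the free α-hydroxyl and the ketone oxygen form a five-membered chelate, and methyl adds 1,2 from the face opposite the sec-butyl group, giving the 5R tertiary alcohol; the alkoxide also suppresses enolisation at C6.

**Step 5**
Reactants: 10 5-bromobenzene-1,3-diol
Product: 11 2-bromo-4,6-dihydroxybenzaldehyde
Conditions: POCl3 (1.2 equiv), DMF (3 equiv), MeCN, 0 °C to rt; then H2O, 50 °C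
Reagents that add atoms: N,N-dimethylformamide CN(C)C=O; water O
Why: Vilsmeier–Haack formylation of the resorcinol at the position ortho to one hydroxyl and para to the other, as with orcinol.

**Step 6**
Reactants: 11 2-bromo-4,6-dihydroxybenzaldehyde
Product: 12 6-bromo-2,4-dihydroxy-3-methylbenzaldehyde
Conditions: MeI (1.1 equiv), KOH (2.2 equiv), MeOH, 0 to 40 °C
Reagents that add atoms: iodomethane CI
Why: Nuclear C-methylation of the acylresorcinol dianion at the carbon between the two oxygens; the other activated carbon is hindered by the neighbouring bromine (modest yield expected, cheap material).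

**Step 7**
Reactants: 9 (3E,5R,6S,7S)-5,7-dimethyl-1-(trimethylsilyl)non-3-en-1-yne-5,6-diol; 12 6-bromo-2,4-dihydroxy-3-methylbenzaldehyde
Product: 13 6-[(3E,5R,6S,7S)-5,6-dihydroxy-5,7-dimethylnon-3-en-1-yn-1-yl]-2,4-dihydroxy-3-methylbenzaldehyde
Conditions: Pd(PPh3)2Cl2 (5 mol %), CuI (10 mol %), CsF (4 equiv), Et3N, DMF, 60 °C
Reagents that add atoms: none
Why: Sonogashira coupling with fluoride-triggered in situ desilylation, so the sensitive terminal enyne is never isolated; the bromide is activated by the ortho aldehyde, and free phenols and the diol are tolerated.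

**Step 8**
Reactants: 13 6-[(3E,5R,6S,7S)-5,6-dihydroxy-5,7-dimethylnon-3-en-1-yn-1-yl]-2,4-dihydroxy-3-methylbenzaldehyde
Product: 15 (7S)-3-[(1E,3R,4S,5S)-3,4-dihydroxy-3,5-dimethylhept-1-en-1-yl]-7-hydroxy-7-methyl-6H-isochromene-6,8(7H)-dione, via dearomatized o-quinol aldehyde 14 (not isolated)
Conditions: ArI* = C2-symmetric 2-iodo-5-methoxy-N1,N3-bis[1-(2,4,6-trimethylphenyl)ethyl]benzene-1,3-dicarboxamide (10 mol %), 2KHSO5·KHSO4·K2SO4 (0.6 equiv), Bu4NHSO4 (10 mol %), EtOAc, 0 °C; then KH2PO4/K2HPO4 buffer (pH 7.2), MeCN, rt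
Reagents that add atoms: potassium peroxymonosulfate [K+].[O-]S(=O)(=O)OO
Why: Proposed new method: catalytic enantioselective hydroxylative dearomatization by a chiral pentavalent iodine species made in situ; KHSO5 oxidises the C2-symmetric iodoarene ArI* to a pseudocyclic iodyl arene (amide C=O···I contacts, the two oxo ligands related by the C2 axis), the more acidic 4-hydroxyl of 13 exchanges onto iodine, and an iodine-bound oxygen is passed intramolecularly to the adjacent, most nucleophilic ring carbon C3 (flanked by both oxygens) on the face set by the two stereogenic amide arms, releasing trivalent iodine for re-oxidation and the o-quinol 14 with the new quaternary carbinol (the later C7); 14 is a vinylogous acid whose hydroxymethylene oxygen adds 6-endo to the alkyne under phosphate buffer and closes the pyran ring; the closest known reactions are the stoichiometric, racemic 2-iodoxybenzoic acid oxidation of 6,8-dihydroxy-2-benzopyrylium salts to azaphilones, stoichiometric chiral iodyl-arene hydroxylative phenol dearomatization, KHSO5-driven 2-iodobenzamide catalysis, and the buffer-mediated cycloisomerization of the same vinylogous acids; the sense of induction must be found by experiment, and the enantiomer of ArI* that gives (3R)-14 is used.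

**Step 9**
Reactants: 15 (7S)-3-[(1E,3R,4S,5S)-3,4-dihydroxy-3,5-dimethylhept-1-en-1-yl]-7-hydroxy-7-methyl-6H-isochromene-6,8(7H)-dione
Product: 16 (7R)-5-chloro-3-[(1E,3R,4S,5S)-3,4-dihydroxy-3,5-dimethylhept-1-en-1-yl]-7-hydroxy-7-methyl-6H-isochromene-6,8(7H)-dione
Conditions: N-chlorosuccinimide (1.05 equiv), MeCN, 0 °C to rt, dark
Reagents that add atoms: N-chlorosuccinimide O=C1CCC(=O)N1Cl
Why: Electrophilic chlorination at C5, the nucleophilic terminus of the O2–C3=C4–C4a=C5 dienol ether, as in known azaphilone halogenations (the C7 descriptor changes from S to R only because chlorine changes the CIP priorities).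

**Step 10**
Reactants: 16 (7R)-5-chloro-3-[(1E,3R,4S,5S)-3,4-dihydroxy-3,5-dimethylhept-1-en-1-yl]-7-hydroxy-7-methyl-6H-isochromene-6,8(7H)-dione
Product: 17 (7R,8S)-5-chloro-3-[(1E,3R,4S,5S)-3,4-dihydroxy-3,5-dimethylhept-1-en-1-yl]-7,8-dihydroxy-7-methyl-7,8-dihydro-6H-isochromen-6-one
Conditions: Me4NBH(OAc)3 (6 equiv), MeCN/AcOH (4:1), −30 °C
Reagents that add atoms: none
Why: Hydroxyl-directed triacetoxyborohydride reduction: the 7-hydroxyl binds boron and hydride is delivered intramolecularly to the adjacent C8 ketone on the face of the 7-OH, giving the trans 7,8-diol (8S); C8 is an ordinary β-alkoxy enone carbonyl, whereas C6 is deactivated as the oxido end of the 6-oxido-2-benzopyrylium resonance form, and the reagent does not reduce undirected ketones.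

**Compound list**
1 | 3-methylpent-2-enal (E isomer drawn) | CC/C(C)=C/C=O | starting material
2 | (S)-3-methylpentanal | CC[C@H](C)CC=O | intermediate
3 | (2S,3S)-3-methyl-1-oxopentan-2-yl benzoate | CC[C@H](C)[C@H](OC(=O)c1ccccc1)C=O | intermediate
4 | 1,4-bis(trimethylsilyl)buta-1,3-diyne | C[Si](C)(C)C#CC#C[Si](C)(C)C | starting material
5 | lithium 4-(trimethylsilyl)buta-1,3-diynide | [Li]C#CC#C[Si](C)(C)C | intermediate
6 | (6S,7S)-5-hydroxy-7-methyl-1-(trimethylsilyl)nona-1,3-diyn-6-yl benzoate (lithium alkoxide in the flask, both C5 epimers) | CC[C@H](C)[C@H](OC(=O)c1ccccc1)C(O)C#CC#C[Si](C)(C)C | intermediate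
7 | (3E,6S,7S)-7-methyl-1-(trimethylsilyl)non-3-en-1-yne-5,6-diol (both C5 epimers) | CC[C@H](C)[C@H](O)C(O)/C=C/C#C[Si](C)(C)C | intermediate
8 | (3E,6S,7S)-6-hydroxy-7-methyl-1-(trimethylsilyl)non-3-en-1-yn-5-one | CC[C@H](C)[C@H](O)C(=O)/C=C/C#C[Si](C)(C)C | intermediate
9 | (3E,5R,6S,7S)-5,7-dimethyl-1-(trimethylsilyl)non-3-en-1-yne-5,6-diol | CC[C@H](C)[C@H](O)[C@](C)(O)/C=C/C#C[Si](C)(C)C | intermediate
10 | 5-bromobenzene-1,3-diol | Oc1cc(O)cc(Br)c1 | starting material
11 | 2-bromo-4,6-dihydroxybenzaldehyde | O=Cc1c(Br)cc(O)cc1O | intermediate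
12 | 6-bromo-2,4-dihydroxy-3-methylbenzaldehyde | O=Cc1c(Br)cc(O)c(C)c1O | intermediate
13 | 6-[(3E,5R,6S,7S)-5,6-dihydroxy-5,7-dimethylnon-3-en-1-yn-1-yl]-2,4-dihydroxy-3-methylbenzaldehyde | CC[C@H](C)[C@H](O)[C@](C)(O)/C=C/C#Cc1cc(O)c(C)c(O)c1C=O | intermediate
14 | (3R)-6-[(3E,5R,6S,7S)-5,6-dihydroxy-5,7-dimethylnon-3-en-1-yn-1-yl]-2,3-dihydroxy-3-methyl-4-oxocyclohexa-1,5-diene-1-carbaldehyde | CC[C@H](C)[C@H](O)[C@](C)(O)/C=C/C#CC1=CC(=O)[C@](C)(O)C(O)=C1C=O | intermediate
15 | (7S)-3-[(1E,3R,4S,5S)-3,4-dihydroxy-3,5-dimethylhept-1-en-1-yl]-7-hydroxy-7-methyl-6H-isochromene-6,8(7H)-dione | CC[C@H](C)[C@H](O)[C@](C)(O)/C=C/C1=CC2=CC(=O)[C@](C)(O)C(=O)C2=CO1 | intermediate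
16 | (7R)-5-chloro-3-[(1E,3R,4S,5S)-3,4-dihydroxy-3,5-dimethylhept-1-en-1-yl]-7-hydroxy-7-methyl-6H-isochromene-6,8(7H)-dione | CC[C@H](C)[C@H](O)[C@](C)(O)/C=C/C1=CC2=C(Cl)C(=O)[C@](C)(O)C(=O)C2=CO1 | intermediate
17 | (7R,8S)-5-chloro-3-[(1E,3R,4S,5S)-3,4-dihydroxy-3,5-dimethylhept-1-en-1-yl]-7,8-dihydroxy-7-methyl-7,8-dihydro-6H-isochromen-6-one | CC[C@H](C)[C@H](O)[C@](C)(O)/C=C/C1=CC2=C(Cl)C(=O)[C@](C)(O)[C@@H](O)C2=CO1 | target

**Step count**
Total steps: 10. Longest linear sequence: 8 (steps 1, 2, 3, 4, 7, 8, 9, 10; compounds 1 → 3 → 7 → 8 → 9 → 13 → 15 → 16 → 17).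

**Steps most likely to fail**

Step 8 (the proposed new method). The chiral iodyl catalyst may give low facial selectivity at C3. KHSO5 may also attack the aldehyde (Dakin-type) or the side-chain glycol before the phenol is consumed. The fallback uses known chemistry; it sets out from 13 and comes back at 15. Compound 13 is oxidised with the stoichiometric copper–dioxygen complex made from the monovalent copper salt Cu(MeCN)4PF6 and the (+)-sparteine surrogate (1R,2S,9S)-11-methyl-7,11-diazatricyclo[7.3.1.0(2,7)]tridecane under O2 (iPr2NEt, DMAP, CH2Cl2, −78 to −10 °C). This is the established enantioselective dearomatization of 6-alkynyl-2,4-dihydroxy-3-methylbenzaldehydes, and this diamine series gives the sclerotiorin-type configuration needed here. It yields the same o-quinol 14, which is closed to 15 with the same phosphate buffer, so no new compound arises (F0).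

Step 10. The borohydride could reduce C6 instead of C8, over-reduce the product (whose C6 ketone is also next to the 7-OH), or add to C1. The fallback sets out from 15 and comes back at 17 by reversing the last two operations. The directed reduction is run on the chlorine-free azaphilone 15, whose C6 carbonyl lacks the activating α-chlorine. This gives (7R,8S)-3-[(1E,3R,4S,5S)-3,4-dihydroxy-3,5-dimethylhept-1-en-1-yl]-7,8-dihydroxy-7-methyl-7,8-dihydro-6H-isochromen-6-one F3. Mild chlorination of F3 with N-chlorosuccinimide in MeCN at C5 then gives 17.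

Step 1. Methyl and ethyl are hard to tell apart on the iminium ion, and the peroxide may interfere with residual Hantzsch ester in the one-pot sequence. The fallback sets out from 1 and comes back at 2, replacing size discrimination with olefin-geometry control. The E isomer of 1 is separated and reduced with NaBH4/CeCl3 to (E)-3-methylpent-2-en-1-ol F1. Hydrogenation of F1 with Ru(OAc)2[(R)-BINAP] and H2 in MeOH, which is stereospecific for the alkene geometry, gives (S)-3-methylpentan-1-ol F2. Oxidation of F2 with TEMPO/PhI(OAc)2 gives 2, which is then benzoyloxylated as a separate operation under the second-stage conditions of step 1 to give 3.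

**Further compounds**
F1 | step 1 | (E)-3-methylpent-2-en-1-ol | CC/C(C)=C/CO
F2 | step 1 | (S)-3-methylpentan-1-ol | CC[C@H](C)CCO
F0 | step 8 | none | none
F3 | step 10 | (7R,8S)-3-[(1E,3R,4S,5S)-3,4-dihydroxy-3,5-dimethylhept-1-en-1-yl]-7,8-dihydroxy-7-methyl-7,8-dihydro-6H-isochromen-6-one | CC[C@H](C)[C@H](O)[C@](C)(O)/C=C/C1=CC2=CC(=O)[C@](C)(O)[C@@H](O)C2=CO1
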